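The numbers in the tables come from a simulation on assumed constants; noise was put on by code.

The products of this flask, mono adduct first among them, are what the starting material loses, so before the run I reckoned that loss.

| setting | autumn | midnight | spring | flask |
|---|---|---|---|---|
| starting material | 13 mM | 30 mM | 20 mM | 20 mM |
| partner | 1.5 equiv | 1.5 equiv | 0.75 equiv | 1.50 equiv |
| remark | run made earlier | run made earlier | run made earlier |  |
| time |  |  |  | 25 min |

| run | time / min | starting material / % | mono adduct / % |
|---|---|---|---|
| autumn | 4.00 | 94 | 5 |
| autumn | 8.00 | 89 | 9 |
| autumn | 12.0 | 88 | 8 |
| autumn | 15.0 | 88 | 9 |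
| autumn | 20.0 | 87 | 13 |
| midnight | 2.00 | 92 | 5 |
| midnight | 5.00 | 85 | 12 |
| midnight | 10.0 | 79 | 15 |
| midnight | 15.0 | 76 | 16 |
| midnight | 20.0 | 71 | 17 |
| spring | 1.50 | 98 | 3 |
| spring | 3.00 | 97 | 3 |
| spring | 6.00 | 92 | 5 |
| spring | 10.0 | 90 | 10 |
| spring | 20.0 | 92 | 10 |

(each reading ± 1.5 percentage points)



- the starting material standing at 25 min, as a percentage of the starting material charged
- the mono adduct standing at 25 min, as a percentage of the starting material charged
- the double product standing at 25 min, as a percentage of the starting material charged
- the triple product standing at 25 min, as a percentage of the starting material charged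

I read the midnight run at both ends. Up to its first reading, the logarithm of the starting material fell by 0.0417 min⁻¹. Between 10.0 min and 20.0 min it fell by 0.0107 min⁻¹, about a quarter of that, though 79 % still stood at the start of that stretch. The fall was dying. Its whole size over its opening pace gave a working time, τ = 8.22 min.

Then I read the last rows against the partner charged. Autumn gave 0.00714 mM⁻¹, midnight 0.00761 mM⁻¹ and spring 0.00556 mM⁻¹, which is close for readings with a scatter of 1.5 percentage points. Pooled, this is the reach, ρ = 0.00711 mM⁻¹: the logarithmic fall of the starting material by the last reading, per mM of partner charged.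

I took the dying of the fall to be the partner going away. This flask was charged with 30.0 mM of partner and ran 3.04 working times, so by my reckoning its starting material should stand near 80.8 % at 25 min, and that level is what to watch.

The forecast gave 80 %, 15 %, 4.3 % and 0.5 % in the asked order, on a different picture from mine: “the first addition looks reversible”.

The flask gave 80.0 %, 14.2 %, 3.09 % and 0.706 %. At 25.0 min the partner, charged in excess, stood at 3.0 % of its charge, less than the starting material's 80 %, so here it was the limiting reagent.

    partner → decomposed reagent (k = 0.116 min⁻¹)
    starting material + double product → side product (k = 1.07 M⁻¹ min⁻¹)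
    starting material + partner → mono adduct (k = 1.01 M⁻¹ min⁻¹)
    partner + double product → triple product (k = 2.47 M⁻¹ min⁻¹)
    partner + mono adduct → double product (k = 2.84 M⁻¹ min⁻¹)

The neighbour with 34 mM of starting material was charged with 51.0 mM of partner, for which ρ gives 69.6 % of that starting material left. Computed, the neighbour's starting material stood at 69.9 % at 25.0 min.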